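## Retrosynthetic overview
1. Target ⇐ senecioylation of C4-OH and desilylation ⇐ MnO2 oxidation of the C8 bis-allylic alcohol ⇐ 11-membered ring closed at C8–C9.
2. The only ring is made last, by an electroreductive Ni/Cr-catalysed macrocyclic Nozaki–Hiyama–Kishi (NHK) coupling of a (Z)-2-(silyloxymethyl)vinyl iodide onto an (E)-enal.
3. The acyclic precursor comes from a Wittig reaction at C6=C7 on an α-hydroxy aldehyde, made by reducing a lactic-acid dioxolanone aldol adduct (C4–C5 bond) with an enal that carries the quaternary carbon.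
4. The quaternary carbon (Cq) comes from a Claisen rearrangement of a (Z)-allylic alcohol derived from (R)-butynol. The enal is formed by cross-metathesis and the vinyl iodide by alkyne hydroalumination and iodination.
5. Order: build the acyclic chain and set all three stereocentres, then close the single ring, then oxidise, acylate and deprotect.

**Assumptions**
- (R)-But-3-yn-2-ol and (R)-lactic acid are bought as single enantiomers.
- The major aldol diastereomer at C4 (step 10) is taken to be the required (R)-carbinol, and the minor isomer is removed by chromatography.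

## Route

**Step 1**
Reactants: 1 (R)-but-3-yn-2-ol; 2 5-bromo-2-methylpent-2-ene
Product: 3 (R)-8-methylnon-7-en-3-yn-2-ol
Conditions: n-BuLi (2.1 equiv), THF, −78 → 0 °C; then 2, HMPA, rt
Reagents that add atoms: none
Why: The alkynyl/alkoxide dianion is alkylated (SN2) at the primary bromide, and the carbinol stereocentre is untouched.

**Step 2**
Reactants: 3
Product: 4 (2R,3Z)-4,8-dimethylnona-3,7-dien-2-ol
Conditions: MeMgBr, CuI (10 mol%), THF, 0 °C → rt
Reagents that add atoms: MeMgBr, C[Mg]Br (CH3 ends up on the future quaternary carbon)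
Why: Alkoxide-directed Cu-catalysed carbomagnesiation (Duboudin type) is a syn addition that puts Me on the alkyne carbon distal to the carbinol, so the homoprenyl chain ends up cis to the carbinol carbon, giving the (Z)-alkene.

**Step 3**
Reactants: 4
Product: 5 (3S)-3,7-dimethyl-3-[(E)-prop-1-enyl]oct-6-enal
Conditions: ethyl vinyl ether, Hg(OAc)2 (cat.), 35 °C; then o-xylene, 170 °C, sealed tube
Reagents that add atoms: ethyl vinyl ether, C=COCC (supplies the CH2CHO unit)
Why: In the chair Claisen transition state of the vinyl ether, the (R)-carbinol has its methyl equatorial and the (Z)-alkene puts the homoprenyl group pseudo-axial, so the new C–C bond forms on one alkene face, transferring the (R)-carbinol to the (S)-quaternary centre with an E-propenyl group.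

**Step 4**
Reactants: 5
Product: 6 (4S)-4,8-dimethyl-4-[(E)-prop-1-enyl]non-7-en-1-yne
Conditions: Bestmann–Ohira reagent, K2CO3, MeOH, rt
Reagents that add atoms: dimethyl (1-diazo-2-oxopropyl)phosphonate, COP(=O)(OC)C(=[N+]=[N-])C(C)=O (supplies C9)
Why: One-carbon homologation of the aldehyde to the terminal alkyne (Ohira–Bestmann) leaves the stereocentre, which is not α to the aldehyde, untouched.

**Step 5**
Reactants: 6
Product: 7 (5S)-5,9-dimethyl-5-[(E)-prop-1-enyl]dec-8-en-2-yn-1-ol
Conditions: n-BuLi, THF, −78 °C; then (CH2O)n, −78 °C → rt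
Reagents that add atoms: paraformaldehyde, C=O (supplies the CH2OH carbon)
Why: The acetylide adds to formaldehyde (hydroxymethylation) to give the propargylic alcohol.

**Step 6**
Reactants: 7
Product: 8 (2Z,5S)-2-iodo-5,9-dimethyl-5-[(E)-prop-1-enyl]deca-2,8-dien-1-ol
Conditions: LiAlH4, AlCl3, THF, 0 °C → rt; then I2, −78 °C
Reagents that add atoms: iodine, II
Why: Corey alkoxide-directed trans-hydroalumination puts H on C3 and Al on C2, and iodinolysis with retention gives the 2-iodoallylic alcohol with I cis to the CH2 chain, which fixes the Z-ring alkene needed later.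

**Step 7**
Reactants: 8
Product: 9 TBS ether of 8
Conditions: TBSCl, imidazole, DMF, rt
Reagents that add atoms: TBSCl, C[Si](C)(Cl)C(C)(C)C
Why: Standard silylation protects the primary alcohol for the later MnO2 and aldol steps.

**Step 8**
Reactants: 9; 10 acrolein
Product: 11 (2E,4S,6Z)-8-(TBSO)-7-iodo-4-methyl-4-(4-methylpent-3-enyl)octa-2,6-dienal
Conditions: Hoveyda–Grubbs II (5 mol%), 10 (10 equiv), CH2Cl2, 40 °C
Reagents that add atoms: none beyond 10
Why: E-selective olefin cross-metathesis swaps the propenyl CH3CH= for OHC–CH=, while the trisubstituted homoprenyl alkene and the vinyl iodide are too hindered to react.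

**Step 9**
Reactants: 12 (R)-lactic acid; 13 pivalaldehyde
Product: 14 (2R,5R)-2-tert-butyl-5-methyl-1,3-dioxolan-4-one
Conditions: p-TsOH (cat.), pentane, Dean–Stark, reflux; recrystallise the cis isomer
Reagents that add atoms: none beyond 12 and 13
Why: Acetalisation gives the cis dioxolanone (Seebach), which carries the lactate configuration and protects the tertiary oxygen.

**Step 10**
Reactants: 14; 11
Product: 15 aldol adduct (C4 R, C5 S as named in the ring, ring C2 R)
Conditions: LDA, THF, −78 °C; then 11, −78 °C
Reagents that add atoms: none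
Why: Self-regeneration-of-stereocentres aldol: the lithium enolate is attacked anti to the tert-butyl group, which retains the lactate configuration at the quaternary carbon, and the Zimmerman–Traxler closed transition state sets the adjacent carbinol.

**Step 11**
Reactants: 15
Product: 16 (2S,3R,4E,6S,8Z)-10-(TBSO)-2,3-dihydroxy-9-iodo-2,6-dimethyl-6-(4-methylpent-3-enyl)deca-4,8-dienal
Conditions: DIBAL-H (2.5 equiv), CH2Cl2, −78 °C; Rochelle salt work-up
Reagents that add atoms: none
Why: Partial reduction of the dioxolanone gives a lactol that collapses on work-up, releasing pivalaldehyde and giving the α-hydroxy aldehyde, which has no α-H and so cannot epimerise.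

**Step 12**
Reactants: 16; 17 (triphenylphosphoranylidene)acetaldehyde
Product: 18 (2E,4R,5R,6E,8S,10Z)-12-(TBSO)-4,5-dihydroxy-11-iodo-4,8-dimethyl-8-(4-methylpent-3-enyl)dodeca-2,6,10-trienal
Conditions: 17 (3 equiv), toluene, 80 °C
Reagents that add atoms: none beyond 17
Why: A stabilised-ylide Wittig reaction gives the (E)-enal (C6=C7) and leaves all stereocentres intact.

**Step 13**
Reactants: 18
Product: 19 macrocyclic dienol (C8 epimeric mixture)
Conditions: CrCl3 (10 mol%), NiCl2·glyme (5 mol%), dtbbpy (5 mol%), TMSCl (3 equiv), nBu4NBF4, DMF/THF, undivided cell, Mg anode / graphite-felt cathode, 2 mA, rt, substrate added by syringe pump to 0.002 M; then 1 M HCl/THF, 0 °C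
Reagents that add atoms: none (TMS ethers formed in situ are removed on work-up)
Why: Proposed new method: cathodic reduction turns Ni(II) into Ni(0), which adds oxidatively to the Z-vinyl iodide, and Cr(II) generated at the cathode transmetalates it, giving a vinyl-Cr(III) species that adds 1,2 intramolecularly to the enal and forms the C8–C9 bond and the 11-membered ring, with TMSCl turning over Cr and Mg2+ from the sacrificial anode acting as Lewis acid; the closest known reactions are the Kishi Ni/Cr NHK coupling and electroreductive Cr-catalysed allylations, applied here to a macrocyclisation onto an enal with an α-branched Z-vinyl iodide, and the new C8 stereocentre is irrelevant because it is oxidised next.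

**Step 14**
Reactants: 19
Product: 20 macrocyclic dienone (TBS ether)
Conditions: activated MnO2 (20 equiv), CH2Cl2, rt
Reagents that add atoms: none
Why: MnO2 selectively oxidises the bis-allylic C8 alcohol, which is far more reactive than the hindered C4 allylic alcohol beside the quaternary carbinol, and it erases the C8 epimeric mixture.

**Step 15**
Reactants: 20; 21 senecioyl chloride
Product: 22 C4 senecioate
Conditions: 21 (2 equiv), DMAP (0.2 equiv), pyridine, CH2Cl2, 0 °C → rt
Reagents that add atoms: none beyond 21
Why: DMAP-catalysed acylation is selective for the secondary allylic C4-OH over the tertiary C5-OH, and both stereocentres are retained.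

**Step 16**
Reactants: 22
Product: 23 target
Conditions: HF·pyridine, pyridine/THF, 0 °C → rt
Reagents that add atoms: none
Why: Fluoride cleaves the primary TBS ether while the senecioate ester, tertiary alcohol and dienone are unaffected.

## Compound list
1 | (R)-but-3-yn-2-ol | C#C[C@@H](C)O | starting material
2 | 5-bromo-2-methylpent-2-ene | CC(C)=CCCBr | starting material
3 | (R)-8-methylnon-7-en-3-yn-2-ol | CC(C)=CCCC#C[C@@H](C)O | intermediate
4 | (2R,3Z)-4,8-dimethylnona-3,7-dien-2-ol | C[C@@H](O)/C=C(\CCC=C(C)C)C | intermediate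
5 | (3S)-3,7-dimethyl-3-[(E)-prop-1-enyl]oct-6-enal | O=CC[C@](C)(CCC=C(C)C)/C=C/C | intermediate
6 | (4S)-4,8-dimethyl-4-[(E)-prop-1-enyl]non-7-en-1-yne | C#CC[C@](C)(CCC=C(C)C)/C=C/C | intermediate
7 | (5S)-5,9-dimethyl-5-[(E)-prop-1-enyl]dec-8-en-2-yn-1-ol | OCC#CC[C@](C)(CCC=C(C)C)/C=C/C | intermediate
8 | (2Z,5S)-2-iodo-5,9-dimethyl-5-[(E)-prop-1-enyl]deca-2,8-dien-1-ol | OC/C(I)=C/C[C@](C)(CCC=C(C)C)/C=C/C | intermediate
9 | TBS ether of 8 | CC(C)(C)[Si](C)(C)OC/C(I)=C/C[C@](C)(CCC=C(C)C)/C=C/C | intermediate
10 | acrolein | C=CC=O | starting material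
11 | (2E,4S,6Z)-8-(TBSO)-7-iodo-4-methyl-4-(4-methylpent-3-enyl)octa-2,6-dienal | O=C/C=C/[C@@](C)(CCC=C(C)C)C/C=C(\I)CO[Si](C)(C)C(C)(C)C | intermediate
12 | (R)-lactic acid | C[C@@H](O)C(=O)O | starting material
13 | pivalaldehyde | CC(C)(C)C=O | starting material
14 | (2R,5R)-2-tert-butyl-5-methyl-1,3-dioxolan-4-one | C[C@H]1O[C@@H](C(C)(C)C)OC1=O | intermediate
15 | aldol adduct of 14 and 11 | C[C@]1(O[C@@H](C(C)(C)C)OC1=O)[C@H](O)/C=C/[C@@](C)(CCC=C(C)C)C/C=C(\I)CO[Si](C)(C)C(C)(C)C | intermediate
16 | α-hydroxy aldehyde (diol) | O=C[C@@](C)(O)[C@H](O)/C=C/[C@@](C)(CCC=C(C)C)C/C=C(\I)CO[Si](C)(C)C(C)(C)C | intermediate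
17 | (triphenylphosphoranylidene)acetaldehyde | O=CC=P(c1ccccc1)(c1ccccc1)c1ccccc1 | starting material
18 | macrocyclisation precursor (enal, vinyl iodide, diol) | O=C/C=C/[C@@](C)(O)[C@H](O)/C=C/[C@@](C)(CCC=C(C)C)C/C=C(\I)CO[Si](C)(C)C(C)(C)C | intermediate
19 | 11-membered dienol (C8 epimers, TBS ether) | CC(C)=CCC[C@]1(C)/C=C/[C@@H](O)[C@](C)(O)/C=C/C(O)/C(CO[Si](C)(C)C(C)(C)C)=C\C1 | intermediate
20 | macrocyclic dienone (TBS ether) | CC(C)=CCC[C@]1(C)/C=C/[C@@H](O)[C@](C)(O)/C=C/C(=O)/C(CO[Si](C)(C)C(C)(C)C)=C\C1 | intermediate
21 | senecioyl (3,3-dimethylacryloyl) chloride | CC(C)=CC(=O)Cl | starting material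
22 | C4 senecioate of 20 | CC(C)=CCC[C@]1(C)/C=C/[C@@H](OC(=O)C=C(C)C)[C@](C)(O)/C=C/C(=O)/C(CO[Si](C)(C)C(C)(C)C)=C\C1 | intermediate
23 | target (CID15817377) | CC(C)=CCC[C@]1(C)/C=C/[C@@H](OC(=O)C=C(C)C)[C@](C)(O)/C=C/C(=O)/C(CO)=C\C1 | target

## Summary
Total steps: 16, including step 9, which makes a building block in parallel. Longest linear sequence: 15 steps (from 1).

**Three steps most likely to fail**
1. **Step 13 (new electroreductive macrocyclic NHK).** The risks are oligomerisation, cathodic reduction of the enal, and strain in forming the 11-membered ring. Fallback: a different ring closure by ring-closing metathesis. Methylenate 16 (Ph3P=CH2), do an intermolecular NHK of the vinyl iodide with acrolein (CrCl2/NiCl2), oxidise with MnO2, then close C6=C7 with Hoveyda–Grubbs II in toluene at 80 °C and 1 mM. All of these are known reactions.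
2. **Step 10 (aldol diastereoselectivity at C4).** Fallback: oxidise the aldol mixture (Dess–Martin) to the C4 enone and reduce it with Zn(BH4)2, using chelation control by the adjacent ring oxygen to set the (R)-carbinol.
3. **Step 8 (cross-metathesis on the hindered neopentyl propenyl alkene).** Fallback: epoxidise the isopropylidene of 9 selectively (1 equiv mCPBA), cleave the propenyl alkene (OsO4/NaIO4), make the enal with 17, and restore the isopropylidene from the epoxide (WCl6/n-BuLi).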